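**Retrosynthetic overview**
- The succinimide is closed last. A primary amide nitrogen acylates onto C16, and this amide comes from an Evans syn-aldol (sets C12 and C13) between a C12 aldehyde and a 3-cyanopropanoyl imide.
- The 7β-OAc comes from allylic hydroxylation of a labd-8(17)-ene to the 7α-OH, followed by Mitsunobu inversion with AcOH.
- Rings A and B form in one biomimetic cationic cascade of an acyclic chloro-diene allylsilane. The C4 cation is released by ionising a tertiary methyl ether, the single C2–Cl stereocentre controls C5, C9 and C10, and Me3Si+ takes the role of the C17 proton.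
- The polyene is built from 3-methoxy-3-methylbutanal and allenyl-Bpin (C2 carbinol, inverted to the chloride), Me3Al/oxirane (E-C10=C5), and 2,3-dihydrofuran/Me3SiCH2Li (C8=C9 allylsilane, C11–C12).
- Ring order: A, then B (same step), then the succinimide.

**Assumptions**
- Labdane numbering is used throughout: decalin C1–C10, C17 = exocyclic CH2, C11/C12 side chain, C13–C16 imide carbons.
- The SMILES reads as 2S,5S,7S,9R,10S,12S,13R, that is 2α-Cl equatorial, 7β-OAc equatorial, normal labdane series.
- (S)-TRIP is taken as the catalyst antipode that gives the (S)-alcohol in step 2. If the opposite sense is found, the (R)-acid is used.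

**Step 1**
Reactants: 1 3-methoxy-3-methylbutan-1-ol
Product: 2 3-methoxy-3-methylbutanal
Conditions: TEMPO (5 mol %), PhI(OAc)2, CH2Cl2, 23 °C
Reagents that add atoms: none
Why: Oxoammonium (TEMPO/PhI(OAc)2) oxidation stops at the aldehyde under almost neutral conditions, so the β-methoxy group is not lost by E1cB, and no stereocentre is involved.

**Step 2**
Reactants: 2 3-methoxy-3-methylbutanal; 3 allenylboronic acid pinacol ester
Product: 5 (S)-6-methoxy-6-methylhept-1-yn-4-ol, via O-Bpin borate ester 4 (not isolated)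
Conditions: (S)-TRIP (5 mol %), 4 Å MS, PhMe, −20 °C; aq. work-up
Reagents that add atoms: none
Why: In this Brønsted-acid-catalysed asymmetric propargylboration the allenylboronate reacts through a closed six-membered SE2′ transition state (only the homopropargylic alcohol forms), and the boronate-bound phosphoric acid leaves the Si face of the aldehyde open, which sets the (S)-carbinol at the future C2.

**Step 3**
Reactants: 5 (S)-6-methoxy-6-methylhept-1-yn-4-ol
Product: 6 (R)-4-chloro-6-methoxy-6-methylhept-1-yne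
Conditions: PPh3, NCS, THF, 0 → 23 °C
Reagents that add atoms: N-chlorosuccinimide, O=C1CCC(=O)N1Cl
Why: In this Appel-type chlorination chloride displaces the alkoxyphosphonium ion by SN2 with inversion, giving the (R)-chloride that has the spatial arrangement of C2 in the target (the descriptor becomes 2S there only because the CIP ranks change after cyclisation).

**Step 4**
Reactants: 6 (R)-4-chloro-6-methoxy-6-methylhept-1-yne; 7 oxirane
Product: 10 (3E,6R)-6-chloro-8-methoxy-4,8-dimethylnon-3-en-1-ol, via alkenyldimethylalane 8 (not isolated), via lithium alkenylalanate 9 (not isolated)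
Conditions: Me3Al (3 equiv), Cp2ZrCl2 (20 mol %), CH2Cl2, −20 → 0 °C; volatiles off, hexane, n-BuLi, −78 → 0 °C; 7, THF, 0 → 23 °C; H2O/Rochelle work-up
Reagents that add atoms: trimethylaluminium, C[Al](C)C
Why: Negishi zirconium-catalysed carboalumination adds Me and Al syn with Al at the terminus, which fixes the E-C10=C5 alkene, and the derived alanate opens oxirane with retention of geometry, while the tertiary ether only binds an extra equivalent of Me3Al and the unactivated secondary chloride is inert at ≤0 °C.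

**Step 5**
Reactants: 10 (3E,6R)-6-chloro-8-methoxy-4,8-dimethylnon-3-en-1-ol
Product: 11 (3E,6R)-6-chloro-1-iodo-8-methoxy-4,8-dimethylnon-3-ene
Conditions: I2, PPh3, imidazole, CH2Cl2, 0 °C
Reagents that add atoms: iodine, II
Why: Garegg–Samuelsson (Appel-type) iodination converts the primary alcohol by SN2, with the secondary chloride, ether and alkene as spectators.

**Step 6**
Reactants: 11 (3E,6R)-6-chloro-1-iodo-8-methoxy-4,8-dimethylnon-3-ene; 12 2,3-dihydrofuran
Product: 14 5-[(3E,6R)-6-chloro-8-methoxy-4,8-dimethylnon-3-en-1-yl]-2,3-dihydrofuran, via 5-lithio-2,3-dihydrofuran 13 (not isolated)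
Conditions: 12, t-BuLi, THF, −78 → 0 °C; 11, DMPU, −30 → 23 °C; NaHCO3 work-up, basic alumina
Reagents that add atoms: none
Why: α-Lithiation of the cyclic enol ether is followed by SN2 alkylation with the primary iodide, which is far more reactive than the secondary chloride, and no stereocentre is formed.

**Step 7**
Reactants: 14 5-[(3E,6R)-6-chloro-8-methoxy-4,8-dimethylnon-3-en-1-yl]-2,3-dihydrofuran
Product: 16 triethyl{[(3Z,7E,10R)-10-chloro-12-methoxy-8,12-dimethyl-4-[(trimethylsilyl)methyl]trideca-3,7-dien-1-yl]oxy}silane, via lithium alkoxide 15 (not isolated)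
Conditions: Ni(cod)2 (5 mol %), Me3SiCH2Li (2 equiv), PhMe, 23 °C; then Et3SiCl, 0 → 23 °C
Reagents that add atoms: (trimethylsilyl)methyllithium, [Li]C[Si](C)(C)C; chlorotriethylsilane, CC[Si](Cl)(CC)CC
Why: Nickel(0)-catalysed dealkoxylative (Wenkert-type) cross-coupling cleaves the C(sp2)–O bond with retention, so CH2SiMe3 takes the place of the ring oxygen cis to the CH2CH2O chain and gives the single (Z)-allylsilane (C7 trans to C11), and the released lithium alkoxide is capped in the same flask.

**Step 8**
Reactants: 16 triethyl{[(3Z,7E,10R)-10-chloro-12-methoxy-8,12-dimethyl-4-[(trimethylsilyl)methyl]trideca-3,7-dien-1-yl]oxy}silane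
Product: 17 2α-chloro-12-(triethylsilyloxy)-13,14,15,16-tetranorlabd-8(17)-ene (trans-decalin, 5α-H, 9α-H, 10β-Me, equatorial Cl)
Conditions: TiCl4 (3 equiv), 2,6-di-tert-butylpyridine (1 equiv), CH2Cl2 (2 mM), −78 °C; Et3N/MeOH, then NaHCO3 quench
Reagents that add atoms: none
Why: Proposed new method: TiCl4 ionises only the tertiary methyl ether (the secondary chloride, both alkenes and the allylsilane are inert to an aprotic Lewis acid while the hindered pyridine traps adventitious HCl), giving the same C4 cation that a class II diterpene cyclase makes by protonation; this cation is relayed through the chair–chair fold with C2–Cl equatorial (the other fold puts Cl 1,3-diaxial to the nascent C4 and C10 methyls), the E-C5=C10 alkene gives the trans fusion, the C7/C11-trans allylsilane gives 9α-H, and loss of Me3Si+ fixes the 8(17)-alkene; the closest known reaction types are allylsilane-terminated cationic polyene cyclisation, Lewis-acid tert-alkylation of allylsilanes by tertiary halides or ethers, and tert-ether/TiCl4-initiated living cationic polymerisation capped by an allylsilane.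

**Step 9**
Reactants: 17 2α-chloro-12-(triethylsilyloxy)-13,14,15,16-tetranorlabd-8(17)-ene
Product: 18 2α-chloro-12-(triethylsilyloxy)-13,14,15,16-tetranorlabd-8(17)-en-7α-ol (axial OH)
Conditions: SeO2 (0.3 equiv), t-BuOOH (3 equiv, decane), CH2Cl2, 0 → 23 °C
Reagents that add atoms: tert-butyl hydroperoxide, CC(C)(C)OO (terminal oxygen source, relayed by selenium dioxide, O=[Se]=O)
Why: In this SeO2/t-BuOOH allylic hydroxylation (ene reaction then [2,3]-sigmatropic shift) the axial 7α-H is the hydrogen aligned with the π bond and oxygen is returned suprafacially, so the axial 7α-alcohol forms, with C7 preferred over the hindered tertiary C9.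

**Step 10**
Reactants: 18 2α-chloro-12-(triethylsilyloxy)-13,14,15,16-tetranorlabd-8(17)-en-7α-ol
Product: 19 2α-chloro-12-(triethylsilyloxy)-13,14,15,16-tetranorlabd-8(17)-en-7β-yl acetate
Conditions: PPh3, DIAD, AcOH, PhMe, 0 → 23 °C
Reagents that add atoms: acetic acid, CC(=O)O
Why: In the Mitsunobu reaction acetate displaces the axial oxyphosphonium group by SN2 from the β face, which installs the acetate and inverts C7 to the equatorial 7β (7S) configuration in one operation.

**Step 11**
Reactants: 19 2α-chloro-12-(triethylsilyloxy)-13,14,15,16-tetranorlabd-8(17)-en-7β-yl acetate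
Product: 20 7β-acetoxy-2α-chloro-13,14,15,16-tetranorlabd-8(17)-en-12-al
Conditions: (COCl)2, DMSO, CH2Cl2, −78 → −40 °C; Et3N, → 0 °C
Reagents that add atoms: none
Why: In a Swern oxidation applied directly to the primary triethylsilyl ether, the chlorosulfonium salt exchanges Et3Si for an alkoxysulfonium ion that collapses to the aldehyde with Et3N, leaving acetate, chloride and alkene untouched.

**Step 12**
Reactants: 21 3-cyanopropanoic acid; 22 (R)-4-benzyloxazolidin-2-one
Product: 24 (R)-4-benzyl-3-(3-cyanopropanoyl)oxazolidin-2-one, via mixed pivalic anhydride 23 (not isolated)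
Conditions: PivCl, Et3N, THF, −20 °C; 22, LiCl, 23 °C
Reagents that add atoms: none
Why: N-acylation of the oxazolidinone by the mixed pivalic anhydride (LiCl/Et3N protocol) occurs at the unhindered cyanopropanoyl carbonyl, and the auxiliary stereocentre is untouched.

**Step 13**
Reactants: 20 7β-acetoxy-2α-chloro-13,14,15,16-tetranorlabd-8(17)-en-12-al; 24 (R)-4-benzyl-3-(3-cyanopropanoyl)oxazolidin-2-one
Product: 27 (R)-4-benzyl-3-[(2R,3S)-2-(cyanomethyl)-3-hydroxy-4-(7β-acetoxy-2α-chloro-11,12,13,14,15,16-hexanorlabd-8(17)-en-9β-yl)butanoyl]oxazolidin-2-one (12S,13R syn-aldol), via Z-boron enolate 25 (not isolated), via boron aldolate 26 (not isolated)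
Conditions: 24, n-Bu2BOTf, Et3N, CH2Cl2, −78 → 0 °C; 20, −78 → 0 °C; pH 7 buffer, MeOH, 30 % H2O2, 0 °C
Reagents that add atoms: none
Why: In the Evans syn-aldol reaction the Z(O)-boron enolate reacts through a Zimmerman–Traxler chair on the face opposite the benzyl group of the (R)-auxiliary, setting 12S and 13R together, and any material from the minor enantiomer of step 2 becomes a separable diastereomer.

**Step 14**
Reactants: 27 syn-aldol adduct
Product: 29 haterumaimide N, via primary amide 28 (not isolated)
Conditions: [PtH(PMe2OH)(PMe2O)2H] (5 mol %), EtOH/H2O 4:1, 70 °C; then Et3N (0.2 equiv), 23 °C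
Reagents that add atoms: water, O
Why: Ghaffar–Parkins platinum-catalysed hydration converts the nitrile to the primary amide at neutral pH, and its nitrogen then attacks the exocyclic imide carbonyl (5-exo-trig N-acylation), expelling the oxazolidinone and closing the succinimide without touching C12, C13 or the acetate.

**Compound list**
1 | 3-methoxy-3-methylbutan-1-ol | COC(C)(C)CCO | starting material
2 | 3-methoxy-3-methylbutanal | COC(C)(C)CC=O | intermediate
3 | allenylboronic acid pinacol ester | C=C=CB1OC(C)(C)C(C)(C)O1 | starting material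
4 | O-Bpin borate ester of 5 | COC(C)(C)C[C@@H](OB1OC(C)(C)C(C)(C)O1)CC#C | intermediate (not isolated)
5 | (S)-6-methoxy-6-methylhept-1-yn-4-ol | COC(C)(C)C[C@@H](O)CC#C | intermediate
6 | (R)-4-chloro-6-methoxy-6-methylhept-1-yne | COC(C)(C)C[C@H](Cl)CC#C | intermediate
7 | oxirane | C1CO1 | starting material
8 | (E)-alkenyldimethylalane | COC(C)(C)C[C@H](Cl)C/C(C)=C/[Al](C)C | intermediate (not isolated)
9 | lithium butyl(alkenyl)dimethylalanate | COC(C)(C)C[C@H](Cl)C/C(C)=C/[Al-](C)(C)CCCC.[Li+] | intermediate (not isolated)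
10 | (3E,6R)-6-chloro-8-methoxy-4,8-dimethylnon-3-en-1-ol | COC(C)(C)C[C@H](Cl)C/C(C)=C/CCO | intermediate
11 | (3E,6R)-6-chloro-1-iodo-8-methoxy-4,8-dimethylnon-3-ene | COC(C)(C)C[C@H](Cl)C/C(C)=C/CCI | intermediate
12 | 2,3-dihydrofuran | C1=COCC1 | starting material
13 | 5-lithio-2,3-dihydrofuran | [Li]C1=CCCO1 | intermediate (not isolated)
14 | 5-[(3E,6R)-6-chloro-8-methoxy-4,8-dimethylnon-3-en-1-yl]-2,3-dihydrofuran | COC(C)(C)C[C@H](Cl)C/C(C)=C/CCC1=CCCO1 | intermediate
15 | lithium (3Z,7E,10R)-alkoxide of the allylsilane | COC(C)(C)C[C@H](Cl)C/C(C)=C/CC/C(C[Si](C)(C)C)=C/CC[O-].[Li+] | intermediate (not isolated)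
16 | (3Z,7E,10R)-chloro-diene allylsilane TES ether (cyclisation substrate) | COC(C)(C)C[C@H](Cl)C/C(C)=C/CC/C(C[Si](C)(C)C)=C/CCO[Si](CC)(CC)CC | intermediate
17 | 2α-chloro-12-(triethylsilyloxy)-13,14,15,16-tetranorlabd-8(17)-ene | C=C1CC[C@H]2C(C)(C)C[C@H](Cl)C[C@]2(C)[C@H]1CCO[Si](CC)(CC)CC | intermediate
18 | 7α-alcohol of 17 | C=C1[C@H](O)C[C@H]2C(C)(C)C[C@H](Cl)C[C@]2(C)[C@H]1CCO[Si](CC)(CC)CC | intermediate
19 | 7β-acetate | C=C1[C@@H](OC(C)=O)C[C@H]2C(C)(C)C[C@H](Cl)C[C@]2(C)[C@H]1CCO[Si](CC)(CC)CC | intermediate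
20 | 7β-acetoxy-2α-chloro-13,14,15,16-tetranorlabd-8(17)-en-12-al | C=C1[C@@H](OC(C)=O)C[C@H]2C(C)(C)C[C@H](Cl)C[C@]2(C)[C@H]1CC=O | intermediate
21 | 3-cyanopropanoic acid | N#CCCC(=O)O | starting material
22 | (R)-4-benzyloxazolidin-2-one | O=C1N[C@H](Cc2ccccc2)CO1 | starting material
23 | 3-cyanopropanoic pivalic anhydride | N#CCCC(=O)OC(=O)C(C)(C)C | intermediate (not isolated)
24 | (R)-4-benzyl-3-(3-cyanopropanoyl)oxazolidin-2-one | N#CCCC(=O)N1[C@H](Cc2ccccc2)COC1=O | intermediate
25 | Z(O)-dibutylboron enolate of 24 | N#CC/C=C(\OB(CCCC)CCCC)N1[C@H](Cc2ccccc2)COC1=O | intermediate (not isolated)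
26 | dibutylboron aldolate | C=C1[C@@H](OC(C)=O)C[C@H]2C(C)(C)C[C@H](Cl)C[C@]2(C)[C@H]1C[C@H](OB(CCCC)CCCC)[C@@H](CC#N)C(=O)N1[C@H](Cc2ccccc2)COC1=O | intermediate (not isolated)
27 | (12S,13R) syn-aldol adduct | C=C1[C@@H](OC(C)=O)C[C@H]2C(C)(C)C[C@H](Cl)C[C@]2(C)[C@H]1C[C@H](O)[C@@H](CC#N)C(=O)N1[C@H](Cc2ccccc2)COC1=O | intermediate
28 | primary amide from 27 | C=C1[C@@H](OC(C)=O)C[C@H]2C(C)(C)C[C@H](Cl)C[C@]2(C)[C@H]1C[C@H](O)[C@@H](CC(N)=O)C(=O)N1[C@H](Cc2ccccc2)COC1=O | intermediate (not isolated)
29 | haterumaimide N (2S,5S,7S,9R,10S,12S,13R) | C=C1[C@@H](OC(C)=O)C[C@H]2C(C)(C)C[C@H](Cl)C[C@]2(C)[C@H]1C[C@H](O)[C@H]1CC(=O)NC1=O | target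

**Step count**
- Total steps: 14.
- Longest linear sequence: 13 (steps 1–11, 13, 14). Step 12 is a one-step side branch.

**Three steps most likely to fail**

**Step 8 (key cascade).**
- Risks: E1 loss from the C4 cation, protodesilylation by traces of HCl, interception of the C8 cation by the silyl ether oxygen, and incomplete facial control by the chloride.
- The fallback sets out from 14 and comes back at 17. It changes the terminator from the allylsilane to the cyclic enol ether.
- 14 itself is treated with TiCl4 and the hindered pyridine at −78 °C. The much more nucleophilic dihydrofuran carbon C9 ends the same chair–chair cascade as a C8 oxocarbenium ion.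
- Aqueous quench gives 2α-chloro-12-hydroxy-13,14,15,16,17-pentanorlabdan-8-one F6, in equilibrium with its hemiketal. C9 can equilibrate to the desired equatorial side chain.
- Et3SiCl/imidazole gives the keto silyl ether F7, and Wittig methylenation with Ph3P=CH2 installs C17 and returns 17.

**Step 10 (Mitsunobu).**
- Risks: the axial allylic oxyphosphonium ion can undergo SN2′ attack at C17 or anti-periplanar E2 elimination to the 6,8(17)-diene.
- The fallback sets out from 18 and comes back at 19. It replaces substitution by redox inversion.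
- Dess–Martin oxidation gives the 7-oxo-8(17)-ene enone F8.
- Luche reduction (NaBH4, CeCl3, MeOH, −78 °C) delivers hydride axially from the α face and gives the equatorial 7β-alcohol F9.
- Ac2O/pyridine/DMAP then gives 19.

**Step 6 (alkylation).**
- Risks: the homoallylic iodide has allylic β-hydrogens, so E2 elimination to a diene can compete, and the basic alkenyllithium also meets the secondary chloride.
- The fallback sets out from 11 (with 13) and comes back at 16. It reverses the polarity and bypasses step 7.
- 11 is exchanged with t-BuLi (2 equiv, Et2O/pentane, −78 °C) to the homoallyllithium F1.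
- CuBr·SMe2 and 13 convert F1 into the mixed lithium cuprate F2.
- On warming, F2 undergoes a 1,2-metallate rearrangement: the alkyl group shifts from Cu to C8 with inversion at the alkenyl carbon and ring opening, giving the alkenylcopper alkoxide F3.
- Iodinolysis gives the (3Z)-iodoalkenol F4, and Et3SiCl/imidazole gives the iodoalkene silyl ether F5.
- Pd(PPh3)4-catalysed Kumada coupling with Me3SiCH2MgCl (THF, 23 °C, retention) gives 16.

**Further compounds**
F1 | step 6 | (3E,6R)-6-chloro-8-methoxy-4,8-dimethylnon-3-en-1-yllithium | COC(C)(C)C[C@H](Cl)C/C(C)=C/CC[Li]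
F2 | step 6 | mixed lithium alkyl(4,5-dihydrofuran-2-yl)cuprate | COC(C)(C)C[C@H](Cl)C/C(C)=C/CC[Cu-]C1=CCCO1.[Li+]
F3 | step 6 | alkenylcopper lithium alkoxide (Cu cis to the CH2CH2O chain) | COC(C)(C)C[C@H](Cl)C/C(C)=C/CC/C([Cu])=C/CC[O-].[Li+]
F4 | step 6 | (3Z,7E,10R)-10-chloro-4-iodo-12-methoxy-8,12-dimethyltrideca-3,7-dien-1-ol | COC(C)(C)C[C@H](Cl)C/C(C)=C/CC/C(I)=C/CCO
F5 | step 6 | triethylsilyl ether of F4 | COC(C)(C)C[C@H](Cl)C/C(C)=C/CC/C(I)=C/CCO[Si](CC)(CC)CC
F6 | step 8 | 2α-chloro-12-hydroxy-13,14,15,16,17-pentanorlabdan-8-one | O=C1CC[C@H]2C(C)(C)C[C@H](Cl)C[C@]2(C)[C@H]1CCO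
F7 | step 8 | 2α-chloro-12-(triethylsilyloxy)-13,14,15,16,17-pentanorlabdan-8-one | O=C1CC[C@H]2C(C)(C)C[C@H](Cl)C[C@]2(C)[C@H]1CCO[Si](CC)(CC)CC
F8 | step 10 | 2α-chloro-12-(triethylsilyloxy)-13,14,15,16-tetranorlabd-8(17)-en-7-one | C=C1C(=O)C[C@H]2C(C)(C)C[C@H](Cl)C[C@]2(C)[C@H]1CCO[Si](CC)(CC)CC
F9 | step 10 | 2α-chloro-12-(triethylsilyloxy)-13,14,15,16-tetranorlabd-8(17)-en-7β-ol | C=C1[C@@H](O)C[C@H]2C(C)(C)C[C@H](Cl)C[C@]2(C)[C@H]1CCO[Si](CC)(CC)CC
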